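**Remark.** Germacrane locants C1–C15 are used for the target and for every intermediate (on the carvone ring: C1, C10, C9, C8, C7, C6). "Upper face" means the face of the six-membered ring that carries the C7 side chain.

## Analysis of the target

The target is a germacranolide: a 10-membered carbocycle (C1–C10) fused at C6–C7 to an α-methylene-γ-butyrolactone (C11, C12, C13). Both ring alkenes are cis within the ring (4E,9Z by the sequence rule): C4=C5 carries the C15 hydroxymethyl on C4 and C9=C10 carries the C14 methyl on C10. The ring stereocentres are C1 (S, free allylic alcohol), C6 (R), C7 (R) and C8 (R, ester of (S)-2-methylbutanoic acid). C6–O is trans to the C7–C11 bond (trans-fused lactone) and C8–O is cis to it, so O6 and O8 are 1,3-anti across C7; C1–O lies on the face opposite C8–O across C9=C10. Sensitive groups are the methylene lactone (a Michael acceptor), the allylic ester and alcohols, and the medium ring, which invites transannular reactions. In particular, a C1 ketone beside a free C8 hydroxyl across the cis alkene would close to a bridged hemiketal and then a furan. The difficulties are closure of a 10-membered ring, the geometry of two trisubstituted alkenes, and three carbinol centres with no rigid template in the open ring. The strategy rests on one feature: C1(O)–C10(C14)=C9–C8(O)–C7(C11)–C6(O) is the carvone ring with C7 in the (R)-carvone configuration, and C1 and C6, bonded in that ring, both carry oxygen. Cutting C1–C6 while inserting C2–C5 therefore turns the six-membered ring into the 10-membered one.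

## Retrosynthetic reasoning

**C15–O and C1–H (40 ⇐ 39 ⇐ 38).** The C15 ether is cleaved last, and the C1 carbinol is traced back to the C1 enone 38. C1 stays a ketone until O8 is acylated, because a free C1 hydroxyl would compete in acylation and oxidation. It is set by a reagent-controlled reduction, since the ring offers no reliable bias at C1.

**Lactone O6–C12 (38 ⇐ 35).** The acyl–oxygen bond is cut and C12 is lowered to the alcohol level. Oxidative lactonisation of the 2-methylene-1,4-diol 35 then needs no separate acid. Only O6 is free at that point, so the 6,12-lactone is the only one that can form.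

**C8 ester and C6–H together (34 ⇐ 31 + 33).** The ester C–O bond and the C6–H bond are cut in one operation, an Evans–Tishchenko reduction of β-hydroxy ketone 31 with aldehyde 33. This relays the C8 configuration to C6 (1,3-anti), installs the ester and tells O6 from O8. C1 must still be masked as its enol ether here, for the hemiketal reason above.

**C4=C5 (30 ⇐ 28 ⇐ 26).** The alkene is traced to dehydrogenation at C5 of ketone 26, where the C6 carbonyl activates exactly that position. Carrying the alkene through the rearrangement would need a different C6 substituent and would not fix its geometry either.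

**C3–C4, the key disconnection (26 ⇐ 23).** Re-forming C1–C6 and cutting C3–C4 of 26 gives the 1,6-dialkenyl cyclohexenol 23. The forward anionic oxy-Cope shift makes the 10-membered ring by four-carbon ring expansion and leaves C6 as a ketone and C1 as an enol ether.

**C5–C6 (23 ⇐ 16 + 20).** The C6 alkenyl group comes from addition of the organometallic derived from iodide 20 (made from alcohol 17) to ketone 16. The forward step must deliver a C6 epimer whose alkenyl group is gauche to the C1 vinyl group.

**C8–O (16 ⇐ 13 ⇐ 12 ⇐ 11).** The C8 oxygen is placed on the six-membered ring. In 11, C1 is quaternary, so C8 is the only ring CH2 allylic to C9=C10, and reduction of enone 12 on a rigid ring sets C8–O cis to the side chain. A γ-oxidation of the C1 enone after ring expansion was rejected: C2, the α′ position, would enolise first, and the facial outcome in the medium ring cannot be argued. The C8 oxygen also steers the alkenyl addition and, later, C6.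

**C1–C2 and the methyl ether (11 ⇐ 10 ⇐ 8 + 9).** The vinyl group is added to the enone carbonyl of 8 with Grignard reagent 9 and the tertiary alkoxide is methylated. The methyl ether is what lets C1 leave the key step as an enol ether.

**C6–O and C12–O (8 ⇐ 7 ⇐ 5 ⇐ 4 ⇐ 2 ⇐ 1).** α′-Hydroxylation of the enone gives the C6 oxygen, and an ene chlorination of the isopropenyl group of (R)-carvone 1 gives the C12 oxygen. Carvone supplies C7, C14 and the cis C9=C10 alkene.

## Alternatives that were turned down

**Alternative 1:** The C9=C10 alkene is disconnected. In the forward step a second-generation Grubbs catalyst enters at an allyl ether relay, forms the C10 alkylidene and closes onto a C9 vinyl group to give the bis-silyl ether A1 of the target.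
- For: all oxygenation and all stereocentres are in place before closure and only deprotection follows. On step count after ring closure it is clearly better than the chosen route.
- Against: a 10-membered ring closed by metathesis to a trisubstituted alkene flanked by two oxygenated allylic carbons is slow and prone to oligomerisation. The carbene can also engage the methylene lactone and C4=C5. The catalyst does not control geometry, although ring strain does favour the cis alkene. C1, C6, C7 and C8 must each be set on an open chain.
- Comparison: the chosen route forms the ring by an intramolecular sigmatropic shift at normal concentration, pays the ring strain with enolate formation, and takes C7, C14 and the C9=C10 geometry from carvone.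

**Alternative 2:** The 10-membered ring is traced to a cis-fused bicyclo[5.3.0] spiro-epoxide by re-forming C1–C5. In the forward step the C1 alkoxide fragments: C1–C5 breaks, the C1 carbonyl and C4=C5 form, and the epoxide opens to the C15 alkoxide, giving A2.
- For: the fragmentation is stereospecific, so the C4=C5 geometry follows from the precursor. This is stronger than the chosen route, where that geometry comes from a selenoxide elimination. The C15 alcohol and the lactone appear in the same step.
- Against: the hydroazulene needs five defined centres and an antiperiplanar alignment of the breaking bonds, a long synthesis in itself. A2 still lacks the exocyclic methylene, and needs C1 reduction and exchange of the C8 silyl ether for the ester.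
- Comparison: the chosen route reaches its precursor from carvone with each new centre set on a six-membered ring, and what it gives up in alkene control it regains in a much shorter approach to the rearrangement substrate.

**Alternative 3:** C8–C9 is disconnected with an alkyne standing in for C9=C10. In the forward step CrCl2 with catalytic NiCl2 turns a C9 iodoalkyne into an alkynylchromium species that adds to the C8 aldehyde, giving the cyclodecenyne A3.
- For: this closure is a dependable macrocyclisation that tolerates dense functionality. It creates the C8 oxygen in the ring-forming step and carries a preset C4=C5 geometry, both points on which it is at least as good as the chosen route.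
- Against: a 10-membered ring holding a linear alkyne unit and a cis alkene is strongly strained. The C8 configuration is not controlled. A3 lacks C14, so the alkyne must later undergo a regio- and stereoselective methyl-metalation between two propargylic oxygens.
- Comparison: the chosen route has C14 and the alkene from the start and sets C8 by a substrate-controlled reduction on a cyclohexenone.

Key step: step 16

## Route

Step 1
Reactants: 1 (R)-(−)-carvone
Product: 2 C12 allylic chloride, (5R)-5-(3-chloroprop-1-en-2-yl)-2-methylcyclohex-2-en-1-one
Conditions: Ca(OCl)2, CO2 (solid), CH2Cl2/H2O, 0 °C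
Reagents that add atoms: calcium hypochlorite, [Ca+2].[O-]Cl.[O-]Cl
Why: Ene-type allylic chlorination by hypochlorous acid; the electron-rich 1,1-disubstituted alkene reacts and the enone alkene does not, and the stereocentre is untouched.

Step 2
Reactants: 2 C12 allylic chloride
Product: 4 C12 allylic alcohol (5R)-5-(3-hydroxyprop-1-en-2-yl)-2-methylcyclohex-2-en-1-one, via allylic acetate 3 (not isolated)
Conditions: KOAc, Bu4NI (cat.), DMF, 60 °C; then K2CO3, MeOH, rt
Reagents that add atoms: potassium acetate, CC(=O)[O-].[K+]
Why: SN2 displacement of a primary allylic chloride by acetate, then base-catalysed transesterification to methanol; no step touches C7.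

Step 3
Reactants: 4 C12 allylic alcohol
Product: 5 C12 tert-butyldiphenylsilyl ether of 4
Conditions: TBDPSCl, imidazole, DMF, rt
Reagents that add atoms: tert-butyl(chloro)diphenylsilane, CC(C)(C)[Si](Cl)(c1ccccc1)c1ccccc1
Why: Standard silylation of a primary alcohol; this silyl ether survives every step up to step 22.

Step 4
Reactants: 5 C12 silyl ether
Product: 7 6-hydroxy enone with C6–OH trans to the C7 side chain, via potassium dienolate 6 (not isolated)
Conditions: KHMDS, THF, −78 °C; then 2-(phenylsulfonyl)-3-phenyloxaziridine, −78 °C; aq. NH4Cl
Reagents that add atoms: 2-(phenylsulfonyl)-3-phenyloxaziridine, O=S(=O)(N1OC1c1ccccc1)c1ccccc1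
Why: Kinetic α′-deprotonation of the enone and oxygen transfer from the oxaziridine to the cross-conjugated enolate, anti to the neighbouring C7 side chain. The C6 configuration serves only to steer step 6 and is removed in step 12.

Step 5
Reactants: 7 6-hydroxy enone
Product: 8 C6 2-naphthylmethyl ether of 7
Conditions: 2-(bromomethyl)naphthalene, Ag2O, CH2Cl2, rt, dark
Reagents that add atoms: 2-(bromomethyl)naphthalene, BrCc1ccc2ccccc2c1
Why: Silver-oxide-mediated alkylation of an α-hydroxy ketone under neutral conditions, so C6 is not epimerised. The ether cannot migrate in step 7, can chelate in step 6 and is removed oxidatively in step 11.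

Step 6
Reactants: 8 C6 naphthylmethyl ether; 9 vinylmagnesium bromide
Product: 10 C1 tertiary alcohol, vinyl on the upper face (cis to the C7 side chain), C1–OH cis to C6–O
Conditions: CH2Cl2/THF, −78 °C; aq. NH4Cl
Reagents that add atoms: none
Why: 1,2-Addition of the Grignard reagent to the α-methyl enone under chelation control: magnesium bridges the carbonyl and the equatorial C6 ether oxygen and the vinyl group enters trans to that ether. The C1 configuration is lost again in step 16.

Step 7
Reactants: 10 C1 tertiary alcohol
Product: 11 C1 methyl ether of 10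
Conditions: KH, MeI, THF, 0 °C
Reagents that add atoms: iodomethane, CI
Why: Williamson methylation of the potassium tertiary alkoxide; the neighbouring ether cannot migrate as a silyl group would.

Step 8
Reactants: 11 C1 methyl ether
Product: 12 C8 enone (C8=O conjugated with C9=C10)
Conditions: Rh2(C6H10NO)4 (dirhodium caprolactamate, cat.), t-BuOOH, NaHCO3, CH2Cl2, rt
Reagents that add atoms: tert-butyl hydroperoxide, CC(C)(C)OO
Why: Radical allylic oxidation of a trisubstituted cyclohexene to the β,β-disubstituted enone. C1 is quaternary, so C8 is the only ring methylene allylic to C9=C10, as in the oxidation of 1-methylcyclohexene-type terpenes at the CH2 next to the alkene CH.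

Step 9
Reactants: 12 C8 enone
Product: 13 C8 allylic alcohol, C8–OH on the upper face (cis to the C7 side chain)
Conditions: LiBH(s-Bu)3, THF, −78 °C; aq. NH4Cl
Reagents that add atoms: none
Why: 1,2-Reduction by a bulky hydride; C10 is fully substituted, which blocks conjugate reduction. The hydride takes the equatorial path on the face opposite the C7 side chain, as in the reduction of 2-alkylcyclohexanones to cis (axial) alcohols.

Step 10
Reactants: 13 C8 allylic alcohol
Product: 14 C8 triethylsilyl ether of 13
Conditions: Et3SiOTf, 2,6-lutidine, CH2Cl2, −78 °C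
Reagents that add atoms: triethylsilyl trifluoromethanesulfonate, CC[Si](CC)(CC)OS(=O)(=O)C(F)(F)F
Why: Silylation of a hindered secondary alcohol with the silyl triflate; the buffered low temperature protects the tertiary doubly allylic methyl ether.

Step 11
Reactants: 14 C8 triethylsilyl ether
Product: 15 C6 alcohol (naphthylmethyl group removed)
Conditions: DDQ, CH2Cl2/pH 7 buffer, rt
Reagents that add atoms: none
Why: Oxidative cleavage of the arylmethyl ether by hydride abstraction and hydrolysis of the oxocarbenium ion; silyl ethers and the methyl ether on quaternary C1 have no comparably activated C–H bond.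

Step 12
Reactants: 15 C6 alcohol
Product: 16 C6 ketone (2-methoxy-2-vinyl cyclohex-3-enone)
Conditions: Dess–Martin periodinane, NaHCO3, CH2Cl2, rt
Reagents that add atoms: none
Why: Neutral oxidation of a hindered secondary alcohol; buffered conditions avoid enolisation at C7, which would epimerise it or expel the C8 silyloxy group.

Step 13
Reactants: 17 propargyl alcohol
Product: 18 4-methoxybenzyl propargyl ether
Conditions: NaH, 4-methoxybenzyl chloride, Bu4NI (cat.), THF/DMF, 0 °C → rt
Reagents that add atoms: 4-methoxybenzyl chloride, COc1ccc(CCl)cc1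
Why: Williamson etherification of a primary alcohol.

Step 14
Reactants: 18 4-methoxybenzyl propargyl ether
Product: 20 (E)-1-iodo-3-(4-methoxybenzyloxy)prop-1-ene, via alkenylzirconocene chloride 19 (not isolated)
Conditions: Cp2Zr(H)Cl, THF, rt; then I2, 0 °C
Reagents that add atoms: iodine, II
Why: syn-Hydrozirconation of the terminal alkyne places zirconium on the terminal carbon, and iodinolysis proceeds with retention, so the (E) geometry of the future C4=C5 unit is fixed.

Step 15
Reactants: 20 (E)-alkenyl iodide; 16 C6 ketone
Product: 23 oxy-Cope precursor (C6 tertiary alcohol with the alkenyl group trans to the C1 vinyl group), via alkenyllithium 21 (not isolated), via alkenylcerium dichloride 22 (not isolated)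
Conditions: t-BuLi, Et2O, −78 °C; CeCl3, THF, −78 °C; then 16, −78 °C; aq. NH4Cl
Reagents that add atoms: none
Why: Iodine–lithium exchange with retention, transmetalation to the weakly basic organocerium and 1,2-addition to the hindered ketone without enolisation at C7. The upper face of the carbonyl is closed by the pseudoaxial C8 silyloxy group, the C7 side chain and the C1 vinyl group, so the alkenyl group enters from the lower face. This gives C6–OH on the upper face and the two alkenyl groups trans-diequatorial; the C6 configuration is lost in step 16.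

Step 16
Reactants: 23 oxy-Cope precursor
Product: 26 10-membered C6 ketone with C1 methyl dienol ether, via potassium alkoxide 24 (not isolated), via potassium enolate 25 (not isolated)
Conditions: KH, 18-crown-6, THF, 0 °C → rt; then AcOH, −78 °C
Reagents that add atoms: none
Why: KH with 18-crown-6 converts 23 into the dissociated potassium alkoxide 24, and the 1,5-diene C3=C2–C1–C6–C5=C4 undergoes the alkoxide-accelerated [3,3] sigmatropic shift: C3–C4 forms as C1–C6 breaks, giving enolate 25, which acetic acid protonates at C5 to ketone 26. The closest known reaction type is the anionic oxy-Cope ring expansion of trans-1,2-dialkenylcyclohexanols to cyclodec-5-enones, in the variant with an alkoxy group on the carbon next to the carbinol, which delivers the second carbonyl as an enol ether. The 10-membered ring is not closed by cyclisation: it arises by four-carbon ring expansion inside a six-atom chair array in which the ring bonds C1–C10 and C6–C7 are equatorial and the two oxygens axial, both alkenyl groups being equatorial on the cyclohexene. The new stereocentre C4 is fixed by this chair together with the (E) geometry of C4=C5, which places CH2OPMB equatorial on the array; the same chair gives the enol ether with C10 and C3 trans and leaves C9=C10 untouched, and both C4 and the enol ether geometry are erased later. The step needs the C1 vinyl group to react rather than the 2-propenyl group on C7, which forms a second 1,5-diene with the C6 alkenyl group through C6–C7; C1–C6 is the bond weakened by the methoxy group and by allylic conjugation with C9=C10, so its cleavage is favoured. The ring alkene C9=C10 could pair with the C6 alkenyl group only through a boat-shaped array and is not expected to compete. Transannular aldol closure of a 1,6-diketone is excluded because C1 leaves the step as a methyl enol ether, and loss of the C8 silyloxy group is avoided because the enolate forms toward C5 and not toward C7.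

Step 17
Reactants: 26 10-membered C6 ketone
Product: 28 C5 phenylselenide of 26 (C5 epimers), via lithium enolate 27 (not isolated)
Conditions: LDA, THF, −78 °C; then PhSeBr, −78 °C
Reagents that add atoms: phenylselenenyl bromide, Br[Se]c1ccccc1
Why: Kinetic deprotonation takes the C5 methylene and not the C7 methine, which is flanked by the side chain and the C8 silyloxy group. The enolate is far more nucleophilic toward the selenium electrophile than the methyl dienol ether.

Step 18
Reactants: 28 C5 phenylselenide
Product: 30 C4=C5 enone (C3 and C6 cis across C4=C5), via selenoxide 29 (not isolated)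
Conditions: 30% H2O2, pyridine, CH2Cl2, 0 °C → rt
Reagents that add atoms: none
Why: Oxidation to the selenoxide and syn elimination; C4–H is the only β-hydrogen, so the regiochemistry is fixed. The C5 epimers can interconvert through the enol in the presence of pyridine, and the elimination should pass through the less strained array that gives the ring-cis enone; excess peroxide and pyridine keep the selenenic acid from adding to the dienol ether.

Step 19
Reactants: 30 C4=C5 enone
Product: 31 C8 hydroxy enone (C8–OH free, C1 still the methyl enol ether)
Conditions: NH4F, MeOH, rt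
Reagents that add atoms: none
Why: Fluoride cleavage of the secondary triethylsilyl ether at near-neutral pH. The acid-labile dienol ether and the primary tert-butyldiphenylsilyl ether are kept, and no alkoxide forms that could trigger a retro-aldol opening.

Step 20
Reactants: 32 (S)-2-methylbutan-1-ol
Product: 33 (S)-2-methylbutanal
Conditions: TEMPO (cat.), NaOCl, KBr, NaHCO3, CH2Cl2/H2O, 0 °C; used at once
Reagents that add atoms: none
Why: Oxoammonium oxidation of a primary alcohol under buffered two-phase conditions, which is known to leave an α-stereocentre intact.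

Step 21
Reactants: 31 C8 hydroxy enone; 33 (S)-2-methylbutanal
Product: 34 C6 alcohol C8 (S)-2-methylbutanoate, C6–OH 1,3-anti to C8–O
Conditions: SmI2 (0.3 equiv), THF, −10 °C
Reagents that add atoms: none
Why: Evans–Tishchenko reduction: the hemiacetal from the C8 hydroxyl and 33 is held with the C6 carbonyl on trivalent samarium and transfers its hydride through a six-membered chair. C6–H therefore arrives on the side of O8 and the new hydroxyl is 1,3-anti to C8–O, which is the (6R) configuration; the acyl group ends on O8 as the required ester, and the reaction is known for β-hydroxy ketones including enones.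

Step 22
Reactants: 34 C6 alcohol C8 ester
Product: 35 C1 enone C6,C12-diol
Conditions: HF·pyridine, THF/H2O, 0 °C → rt
Reagents that add atoms: water, O
Why: Protonation of the dienol ether at C2 and hydrolysis gives the C1 enone conjugated with the unchanged cis C9=C10 alkene, and the same medium cleaves the primary silyl ether. O8 is now acylated, so the C1 ketone cannot close onto it.

Step 23
Reactants: 35 C1 enone C6,C12-diol
Product: 38 α-methylene lactone C1 enone (C15 PMB ether), via C12 enal 36 (not isolated), via lactol 37 (not isolated)
Conditions: TEMPO (cat.), PhI(OAc)2, CH2Cl2, rt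
Reagents that add atoms: none
Why: Chemoselective oxidation of the primary allylic alcohol to the enal, lactol formation with the C6 hydroxyl and a second oxidation give the γ-lactone, a known route from 2-methylene-1,4-diols. The fusion is trans because C6 and C7 are already set.

Step 24
Reactants: 38 α-methylene lactone C1 enone
Product: 39 C15 PMB ether of the target, (1S)-alcohol
Conditions: (R)-Me-CBS oxazaborolidine, catecholborane, toluene, −78 °C; MeOH
Reagents that add atoms: none
Why: Corey–Bakshi–Shibata 1,2-reduction of the enone; with the alkenyl side (C10) as the large group and C2 as the small group, the (R)-catalyst delivers hydride to the face that gives the (1S)-alcohol. At −78 °C catecholborane does not reduce the methylene lactone or the ester.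

Step 25
Reactants: 39 C15 PMB ether of the target
Product: 40 target, CNP0526758.1
Conditions: DDQ, CH2Cl2/pH 7 buffer, 0 °C
Reagents that add atoms: none
Why: Oxidative removal of the 4-methoxybenzyl ether under buffered conditions, which the methylene lactone, the ester and the allylic alcohol tolerate.

## Compound list

1 | (R)-(−)-carvone | CC1=CC[C@H](CC1=O)C(C)=C | starting material
2 | C12 allylic chloride, (5R)-5-(3-chloroprop-1-en-2-yl)-2-methylcyclohex-2-en-1-one | O=C1C(C)=CC[C@@H](C(=C)CCl)C1 | intermediate
3 | allylic acetate of 4 | O=C1C(C)=CC[C@@H](C(=C)COC(C)=O)C1 | intermediate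
4 | C12 allylic alcohol, (5R)-5-(3-hydroxyprop-1-en-2-yl)-2-methylcyclohex-2-en-1-one | O=C1C(C)=CC[C@@H](C(=C)CO)C1 | intermediate
5 | C12 tert-butyldiphenylsilyl ether of 4 | O=C1C(C)=CC[C@@H](C(=C)CO[Si](c2ccccc2)(c2ccccc2)C(C)(C)C)C1 | intermediate
6 | potassium cross-conjugated dienolate of 5 | CC1=CC[C@@H](C(=C)CO[Si](c2ccccc2)(c2ccccc2)C(C)(C)C)C=C1[O-].[K+] | intermediate
7 | 6-hydroxy enone, C6–OH trans to the C7 side chain | O=C1C(C)=CC[C@@H](C(=C)CO[Si](c2ccccc2)(c2ccccc2)C(C)(C)C)[C@@H]1O | intermediate
8 | C6 2-naphthylmethyl ether of 7 | O=C1C(C)=CC[C@@H](C(=C)CO[Si](c2ccccc2)(c2ccccc2)C(C)(C)C)[C@@H]1OCc3ccc4ccccc4c3 | intermediate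
9 | vinylmagnesium bromide | C=C[Mg]Br | starting material
10 | C1 tertiary alcohol, vinyl cis to the C7 side chain, C1–OH cis to C6–O | C=C[C@@]1(O)C(C)=CC[C@@H](C(=C)CO[Si](c2ccccc2)(c2ccccc2)C(C)(C)C)[C@@H]1OCc3ccc4ccccc4c3 | intermediate
11 | C1 methyl ether of 10 | C=C[C@@]1(OC)C(C)=CC[C@@H](C(=C)CO[Si](c2ccccc2)(c2ccccc2)C(C)(C)C)[C@@H]1OCc3ccc4ccccc4c3 | intermediate
12 | C8 enone | C=C[C@@]1(OC)C(C)=CC(=O)[C@@H](C(=C)CO[Si](c2ccccc2)(c2ccccc2)C(C)(C)C)[C@@H]1OCc3ccc4ccccc4c3 | intermediate
13 | C8 allylic alcohol, C8–OH cis to the C7 side chain | C=C[C@@]1(OC)C(C)=C[C@@H](O)[C@@H](C(=C)CO[Si](c2ccccc2)(c2ccccc2)C(C)(C)C)[C@@H]1OCc3ccc4ccccc4c3 | intermediate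
14 | C8 triethylsilyl ether of 13 | C=C[C@@]1(OC)C(C)=C[C@@H](O[Si](CC)(CC)CC)[C@@H](C(=C)CO[Si](c2ccccc2)(c2ccccc2)C(C)(C)C)[C@@H]1OCc3ccc4ccccc4c3 | intermediate
15 | C6 alcohol | C=C[C@@]1(OC)C(C)=C[C@@H](O[Si](CC)(CC)CC)[C@@H](C(=C)CO[Si](c2ccccc2)(c2ccccc2)C(C)(C)C)[C@@H]1O | intermediate
16 | C6 ketone | C=C[C@@]1(OC)C(C)=C[C@@H](O[Si](CC)(CC)CC)[C@@H](C(=C)CO[Si](c2ccccc2)(c2ccccc2)C(C)(C)C)C1=O | intermediate
17 | propargyl alcohol | C#CCO | starting material
18 | 4-methoxybenzyl propargyl ether | C#CCOCc1ccc(OC)cc1 | intermediate
19 | (E)-alkenylzirconocene chloride | Cl[Zr](/C=C/COCc1ccc(OC)cc1)(C1C=CC=C1)C1C=CC=C1 | intermediate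
20 | (E)-1-iodo-3-(4-methoxybenzyloxy)prop-1-ene | I/C=C/COCc1ccc(OC)cc1 | intermediate
21 | (E)-3-(4-methoxybenzyloxy)prop-1-enyllithium | [Li]/C=C/COCc1ccc(OC)cc1 | intermediate
22 | (E)-alkenylcerium dichloride | Cl[Ce](Cl)/C=C/COCc1ccc(OC)cc1 | intermediate
23 | oxy-Cope precursor: 1-methoxy-1-vinyl-6-hydroxy-6-[(E)-alkenyl] cyclohexene, C8 triethylsilyl ether, C12 TBDPS ether, C15 PMB ether | C=C[C@@]1(OC)C(C)=C[C@@H](O[Si](CC)(CC)CC)[C@@H](C(=C)CO[Si](c2ccccc2)(c2ccccc2)C(C)(C)C)[C@]1(O)/C=C/COCc1ccc(OC)cc1 | intermediate
24 | potassium C6 alkoxide of 23 | C=C[C@@]1(OC)C(C)=C[C@@H](O[Si](CC)(CC)CC)[C@@H](C(=C)CO[Si](c2ccccc2)(c2ccccc2)C(C)(C)C)[C@]1([O-])/C=C/COCc1ccc(OC)cc1.[K+] | intermediate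
25 | potassium C5=C6 enolate of the 10-membered ring | [C@@H]1(O[Si](CC)(CC)CC)/C=C(C)\C(OC)=C\C[C@@H](COCc2ccc(OC)cc2)/C=C(\[O-])[C@@H]1C(=C)CO[Si](c3ccccc3)(c3ccccc3)C(C)(C)C.[K+] | intermediate
26 | 10-membered C6 ketone with C1 methyl dienol ether | [C@@H]1(O[Si](CC)(CC)CC)/C=C(C)\C(OC)=C\C[C@@H](COCc2ccc(OC)cc2)CC(=O)[C@@H]1C(=C)CO[Si](c3ccccc3)(c3ccccc3)C(C)(C)C | intermediate
27 | lithium C5=C6 enolate of 26 (enolate geometry not defined) | [C@@H]1(O[Si](CC)(CC)CC)/C=C(C)\C(OC)=C\C[C@@H](COCc2ccc(OC)cc2)C=C([O-])[C@@H]1C(=C)CO[Si](c3ccccc3)(c3ccccc3)C(C)(C)C.[Li+] | intermediate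
28 | C5 phenylselenide of 26 (C5 epimers) | [C@@H]1(O[Si](CC)(CC)CC)/C=C(C)\C(OC)=C\C[C@@H](COCc2ccc(OC)cc2)C([Se]c2ccccc2)C(=O)[C@@H]1C(=C)CO[Si](c3ccccc3)(c3ccccc3)C(C)(C)C | intermediate
29 | C5 selenoxide | [C@@H]1(O[Si](CC)(CC)CC)/C=C(C)\C(OC)=C\C[C@@H](COCc2ccc(OC)cc2)C([Se](=O)c2ccccc2)C(=O)[C@@H]1C(=C)CO[Si](c3ccccc3)(c3ccccc3)C(C)(C)C | intermediate
30 | C4=C5 enone, ring-cis | [C@@H]1(O[Si](CC)(CC)CC)/C=C(C)\C(OC)=C\C/C(COCc2ccc(OC)cc2)=C\C(=O)[C@@H]1C(=C)CO[Si](c3ccccc3)(c3ccccc3)C(C)(C)C | intermediate
31 | C8 hydroxy enone | [C@@H]1(O)/C=C(C)\C(OC)=C\C/C(COCc2ccc(OC)cc2)=C\C(=O)[C@@H]1C(=C)CO[Si](c3ccccc3)(c3ccccc3)C(C)(C)C | intermediate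
32 | (S)-2-methylbutan-1-ol | CC[C@H](C)CO | starting material
33 | (S)-2-methylbutanal | CC[C@H](C)C=O | intermediate
34 | C6 alcohol C8 (S)-2-methylbutanoate | [C@@H]1(OC(=O)[C@@H](C)CC)/C=C(C)\C(OC)=C\C/C(COCc2ccc(OC)cc2)=C\[C@@H](O)[C@@H]1C(=C)CO[Si](c3ccccc3)(c3ccccc3)C(C)(C)C | intermediate
35 | C1 enone C6,C12-diol | [C@@H]1(OC(=O)[C@@H](C)CC)/C=C(C)\C(=O)CC/C(COCc2ccc(OC)cc2)=C\[C@@H](O)[C@@H]1C(=C)CO | intermediate
36 | C12 enal | [C@@H]1(OC(=O)[C@@H](C)CC)/C=C(C)\C(=O)CC/C(COCc2ccc(OC)cc2)=C\[C@@H](O)[C@@H]1C(=C)C=O | intermediate
37 | lactol (C12 epimers) | C=C1C(O)O[C@@H]2/C=C(/COCc3ccc(OC)cc3)CCC(=O)/C(C)=C\[C@@H](OC(=O)[C@@H](C)CC)[C@@H]12 | intermediate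
38 | α-methylene lactone C1 enone, C15 PMB ether | C=C1C(=O)O[C@@H]2/C=C(/COCc3ccc(OC)cc3)CCC(=O)/C(C)=C\[C@@H](OC(=O)[C@@H](C)CC)[C@@H]12 | intermediate
39 | C15 PMB ether of the target | C=C1C(=O)O[C@@H]2/C=C(/COCc3ccc(OC)cc3)CC[C@H](O)/C(C)=C\[C@@H](OC(=O)[C@@H](C)CC)[C@@H]12 | intermediate
40 | CNP0526758.1 | C=C1C(=O)O[C@@H]2/C=C(/CO)CC[C@H](O)/C(C)=C\[C@@H](OC(=O)[C@@H](C)CC)[C@@H]12 | target

## Step count and risk

Total step count: 25. Longest linear sequence: 22 (steps 1–12, 15–19 and 21–25).

**Step 16 (key step).** What is most likely to go wrong is a competing sigmatropic shift through the 2-propenyl group on C7. A second risk is stepwise heterolysis of C1–C6 followed by recombination at C1, which would expand the ring by two carbons only, because the departing fragment is a well-stabilised alkoxy-pentadienyl unit. A third is silyl transfer from O8 to the neighbouring alkoxide before rearrangement. The fallback is the neutral variant, which sets out from 23. Silylation with Me3SiOTf and 2,6-lutidine gives the trimethylsilyl ether F1. Heating F1 in o-dichlorobenzene at about 160 °C in a sealed tube should bring about the concerted siloxy-Cope shift to the trimethylsilyl enol ether F2, without a free anion that could fragment or accept a silyl group. Methanolysis of F2 with K2CO3 in MeOH at 0 °C returns to the route at 26.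

**Step 8.** Hydrogen abstraction may also occur at the naphthylmethyl CH2, at C12 or at C7, and the β-alkoxy enone may lose its C6 oxygen under base as it forms. The fallback sets out from 11. Epoxidation of the trisubstituted ring alkene with mCPBA gives epoxide F3. Opening at the less hindered C9 with PhSeNa (from PhSeSePh and NaBH4 in EtOH) gives hydroxy selenide F4. Oxidation with H2O2 and syn elimination, possible only toward C8, gives the tertiary allylic alcohol F5. Oxidative 1,3-transposition of F5 with IBX in DMSO comes back to the route at 12.

**Step 18.** The syn elimination may run through the C5 epimer that places C3 and C6 trans, giving the wrong alkene geometry, or selenenic acid may add to the dienol ether. The fallback sets out from 26. Kinetic silylation (LDA, Me3SiCl, THF, −78 °C) gives the trimethylsilyl enol ether F6. Saegusa–Ito oxidation of F6 with Pd(OAc)2 in MeCN returns to the route at 30. The palladium enolate can reach C4–H from either face, and reversible β-hydride elimination lets the geometry settle on the less strained ring-cis enone.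

**Step 21.** Hydride transfer may be slow if the ring cannot hold the C8 hemiacetal and the C6 carbonyl on one samarium centre, and aldehyde 33 may epimerise at its α-carbon before it is consumed. The fallback sets out from 31 and separates the two events. Esterification with (S)-2-methylbutanoic acid (CC[C@H](C)C(=O)O; EDC, catalytic DMAP, CH2Cl2, 0 °C) gives the β-acyloxy enone F7. 1,2-Reduction of the C6 ketone of F7 with Zn(BH4)2 in Et2O at −20 °C, now under Felkin-type substrate control, returns to the route at 34.

**Step 24.** Facial selectivity may be poor if the ring conformation opposes the catalyst, and the methylene lactone may suffer conjugate reduction. The fallback sets out from 38. Luche reduction (NaBH4, CeCl3, MeOH, −78 °C) under substrate control is tried first. If it gives the (1R)-alcohol F8, Mitsunobu inversion with chloroacetic acid (PPh3, DIAD, THF, 0 °C) gives the (1S)-chloroacetate F9. Cleavage of F9 with thiourea and NaHCO3 in EtOH returns to the route at 39.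

## Further compounds

F1 | step 16 | trimethylsilyl ether of 23 | C=C[C@@]1(OC)C(C)=C[C@@H](O[Si](CC)(CC)CC)[C@@H](C(=C)CO[Si](c2ccccc2)(c2ccccc2)C(C)(C)C)[C@]1(O[Si](C)(C)C)/C=C/COCc1ccc(OC)cc1
F2 | step 16 | trimethylsilyl enol ether of 26 (C7 and C4 trans across C5=C6) | [C@@H]1(O[Si](CC)(CC)CC)/C=C(C)\C(OC)=C\C[C@@H](COCc2ccc(OC)cc2)/C=C(\O[Si](C)(C)C)[C@@H]1C(=C)CO[Si](c3ccccc3)(c3ccccc3)C(C)(C)C
F3 | step 8 | C9,C10-epoxide of 11 (epoxide face not defined) | C=C[C@@]1(OC)C5(C)OC5C[C@@H](C(=C)CO[Si](c2ccccc2)(c2ccccc2)C(C)(C)C)[C@@H]1OCc3ccc4ccccc4c3
F4 | step 8 | C10 hydroxy C9 phenylselenide | C=C[C@@]1(OC)C(C)(O)C([Se]c5ccccc5)C[C@@H](C(=C)CO[Si](c2ccccc2)(c2ccccc2)C(C)(C)C)[C@@H]1OCc3ccc4ccccc4c3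
F5 | step 8 | C10 tertiary allylic alcohol with C8=C9 | C=C[C@@]1(OC)C(C)(O)C=C[C@@H](C(=C)CO[Si](c2ccccc2)(c2ccccc2)C(C)(C)C)[C@@H]1OCc3ccc4ccccc4c3
F6 | step 18 | trimethylsilyl enol ether of 26 from kinetic enolisation (C7 and C4 cis across C5=C6) | [C@@H]1(O[Si](CC)(CC)CC)/C=C(C)\C(OC)=C\C[C@@H](COCc2ccc(OC)cc2)/C=C(/O[Si](C)(C)C)[C@@H]1C(=C)CO[Si](c3ccccc3)(c3ccccc3)C(C)(C)C
F7 | step 21 | C8 (S)-2-methylbutanoate of 31 | [C@@H]1(OC(=O)[C@@H](C)CC)/C=C(C)\C(OC)=C\C/C(COCc2ccc(OC)cc2)=C\C(=O)[C@@H]1C(=C)CO[Si](c3ccccc3)(c3ccccc3)C(C)(C)C
F8 | step 24 | (1R)-epimer of 39 | C=C1C(=O)O[C@@H]2/C=C(/COCc3ccc(OC)cc3)CC[C@@H](O)/C(C)=C\[C@@H](OC(=O)[C@@H](C)CC)[C@@H]12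
F9 | step 24 | (1S)-chloroacetate of 39 | C=C1C(=O)O[C@@H]2/C=C(/COCc3ccc(OC)cc3)CC[C@H](OC(=O)CCl)/C(C)=C\[C@@H](OC(=O)[C@@H](C)CC)[C@@H]12
A1 | alternative 1 | bis-tert-butyldimethylsilyl ether of the target | C=C1C(=O)O[C@@H]2/C=C(/CO[Si](C)(C)C(C)(C)C)CC[C@H](O[Si](C)(C)C(C)(C)C)/C(C)=C\[C@@H](OC(=O)[C@@H](C)CC)[C@@H]12
A2 | alternative 2 | 10-membered C1 enone lactone with free C15 alcohol and C8 silyl ether | C1C(=O)O[C@@H]2/C=C(/CO)CCC(=O)/C(C)=C\[C@@H](O[Si](C)(C)C(C)(C)C)[C@@H]12
A3 | alternative 3 | 10-membered cyclodecenyne C8 alcohol | O([Si](CC)(CC)CC)[C@@H]1/C=C(/CO[Si](C)(C)C(C)(C)C)CC[C@H](O[Si](C)(C)C(C)(C)C)C#C[C@@H](O)[C@H]1C(=C)CO[Si](CC)(CC)CC
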